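**Plan**

- Retrosynthesis: the quinone methide is first taken back to its leuco triarylmethane. The two bonds from the carbon on C1 of ring A (the central benzene) to the para carbons of the two phenol-derived rings are then cut together, leaving a ring A aldehyde and two molecules of phenol.
- Enabling feature: that carbon carries a 4-hydroxyphenyl ring and a quinone methide ring, i.e. two phenol units bound through their para carbons to one carbon (the benzaurin chromophore). It is therefore an aryl aldehyde carbon after two para-arylations and one oxidation.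
- The aldehyde is cut further at the biaryl bond A–D (Suzuki–Miyaura at C–Cl), at the bond from ring A to the alkyne (Sonogashira at C–Br) and at the C1–CHO bond (lithiation between Br and Cl).
- Forward: no ring is built. Ring A is bought as (2-bromo-4-chlorophenyl)methanol, formylated, joined to the alkyne arm (ring C), then to ring D, then to two phenols, deprotected and oxidised.
- Every phenolic and benzylic oxygen outside the two new phenol rings travels as a pivalate: deactivating and acid-stable for the condensation, and removed by methoxide instead of a Lewis acid.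
- Stereochemistry: the target has no stereocentre and no double bond with defined geometry, so nothing has to be controlled.

Key step: step 10

Assumption: selaginellin F is taken as the open quinone methide drawn in the SMILES, and the A–D biaryl axis (two ortho substituents only) is treated as freely rotating.

**Route**

Step 1
Reactants: 1 (2-bromo-4-chlorophenyl)methanol
Product: 3 2-bromo-6-chloro-3-(hydroxymethyl)benzaldehyde, via C3-lithiated lithium alkoxide 2 (not isolated)
Conditions: LiN(iPr)2 (2.3 equiv), THF, −78 °C; DMF, −78 → −40 °C; 1 M HCl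
Reagents that add atoms: N,N-dimethylformamide, CN(C)C=O
Why: Directed ortho-metalation followed by formylation: after the hydroxyl is masked as its lithium alkoxide, the second equivalent of amide base should remove the ring proton flanked by Br and Cl (the most acidic one), and at −78 °C the 2,6-dihaloaryllithium should neither lose lithium halide nor migrate before DMF traps it.

Step 2
Reactants: 3 2-bromo-6-chloro-3-(hydroxymethyl)benzaldehyde
Product: 4 (2-bromo-4-chloro-3-formylphenyl)methyl pivalate
Conditions: PivCl, Et3N, DMAP (cat.), CH2Cl2, 0 °C → rt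
Reagents that add atoms: pivaloyl chloride, CC(C)(C)C(Cl)=O
Why: DMAP-catalysed acylation of a primary benzylic alcohol, which leaves the aldehyde and both aryl halides untouched.

Step 3
Reactants: 5 4-iodophenol
Product: 6 4-iodophenyl pivalate
Conditions: PivCl, Et3N, DMAP (cat.), CH2Cl2, 0 °C → rt
Reagents that add atoms: pivaloyl chloride, CC(C)(C)C(Cl)=O
Why: Routine O-acylation of a phenol, giving an ester that turns the later alkyne aryl group from an electron donor into a weakly deactivated ring.

Step 4
Reactants: 6 4-iodophenyl pivalate; 7 ethynyltrimethylsilane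
Product: 8 4-[(trimethylsilyl)ethynyl]phenyl pivalate
Conditions: Pd(PPh3)2Cl2 (2 mol %), CuI (2 mol %), Et3N, THF, rt
Reagents that add atoms: none
Why: Sonogashira coupling of an aryl iodide at room temperature, conditions under which an aryl pivalate is not attacked by the tertiary amine.

Step 5
Reactants: 8 4-[(trimethylsilyl)ethynyl]phenyl pivalate
Product: 9 4-ethynylphenyl pivalate
Conditions: Bu4NF (1.1 equiv), AcOH (1.2 equiv), THF, 0 °C
Reagents that add atoms: none
Why: Fluoride-induced protodesilylation of an alkynylsilane, buffered with acetic acid so that the aryl ester is not cleaved by basic fluoride.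

Step 6
Reactants: 10 4-bromobenzene-1,3-diol (4-bromoresorcinol)
Product: 11 4-bromo-1,3-phenylene bis(pivalate)
Conditions: PivCl (2.4 equiv), Et3N, DMAP (cat.), CH2Cl2, 0 °C → rt
Reagents that add atoms: pivaloyl chloride, CC(C)(C)C(Cl)=O
Why: Double O-acylation of a resorcinol, which installs the two electron-withdrawing groups that later keep ring D from acting as a Friedel–Crafts nucleophile.

Step 7
Reactants: 11 4-bromo-1,3-phenylene bis(pivalate)
Product: 12 4-(4,4,5,5-tetramethyl-1,3,2-dioxaborolan-2-yl)-1,3-phenylene bis(pivalate)
Conditions: B2pin2, Pd(dppf)Cl2 (3 mol %), KOAc, 1,4-dioxane, 85 °C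
Reagents that add atoms: bis(pinacolato)diboron, CC1(C)OB(OC1(C)C)B1OC(C)(C)C(C)(C)O1
Why: Miyaura borylation of an aryl bromide, whose weak acetate base is known to tolerate aryl esters.

Step 8
Reactants: 4 (2-bromo-4-chloro-3-formylphenyl)methyl pivalate; 9 4-ethynylphenyl pivalate
Product: 13 (4-chloro-3-formyl-2-{[4-(pivaloyloxy)phenyl]ethynyl}phenyl)methyl pivalate
Conditions: Pd(PPh3)2Cl2 (5 mol %), CuI (5 mol %), Et3N, THF, 60 °C
Reagents that add atoms: none
Why: Sonogashira coupling that should be chemoselective for the C–Br bond, which is activated by the ortho formyl group, because a triphenylphosphine-ligated palladium catalyst does not insert into the aryl chloride at this temperature.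

Step 9
Reactants: 13 (4-chloro-3-formyl-2-{[4-(pivaloyloxy)phenyl]ethynyl}phenyl)methyl pivalate; 12 4-(4,4,5,5-tetramethyl-1,3,2-dioxaborolan-2-yl)-1,3-phenylene bis(pivalate)
Product: 14 6-[2,4-bis(pivaloyloxy)phenyl]-3-[(pivaloyloxy)methyl]-2-{[4-(pivaloyloxy)phenyl]ethynyl}benzaldehyde
Conditions: Pd(OAc)2 (5 mol %), SPhos (10 mol %), K3PO4 (finely ground), toluene, 80 °C
Reagents that add atoms: none
Why: Suzuki–Miyaura coupling of an aryl chloride activated by its ortho formyl group, for which SPhos-ligated palladium is a standard catalyst, run with nearly anhydrous phosphate in toluene so that the four pivalates are spared.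

Step 10
Reactants: 14 6-[2,4-bis(pivaloyloxy)phenyl]-3-[(pivaloyloxy)methyl]-2-{[4-(pivaloyloxy)phenyl]ethynyl}benzaldehyde; 15 phenol (large excess, two molecules incorporated)
Product: 17 leuco triarylmethane (14 in which CHO has become a bis(4-hydroxyphenyl)methyl group), via benzhydrol 16 (not isolated)
Conditions: PhOH (30 equiv), MsOH (2 equiv), CH2Cl2, 0 °C → rt
Reagents that add atoms: none
Why: MsOH protonates the aldehyde of 14 and phenol attacks through its para carbon to give benzhydrol 16; this ionises at once to a benzylic cation stabilised by the new 4-hydroxyphenyl ring (a protonated para-quinone methide), which is captured by the para carbon of a second phenol. This is the Baeyer condensation by which aryl aldehydes and phenols give 4,4'-dihydroxytriarylmethanes, the leuco stage of benzaurin. Two C–C bonds form at the former aldehyde carbon, no ring closes and no stereocentre arises, since the new carbon carries two identical aryl groups. The step needs para attack twice, capture by external phenol instead of ring D, and an untouched triple bond: the carbonyl carbon lies between ring D and the alkynyl group and should be too crowded for ortho attack, phenol is present in thirty-fold excess, and ring D is deactivated by its two pivalate groups while its only carbon able to close a fluorene (C6') is meta to both oxygens. The 4-pivaloyloxyphenyl group makes the alkyne far less basic than a 4-alkoxyphenyl alkyne, so protonation of the triple bond and closure onto the carbonyl oxygen to an isochromenylium ion should not compete with a limited amount of acid at room temperature. The hindered pivalates should resist acyl transfer to phenol, and any partial loss would be levelled in step 11.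

Step 11
Reactants: 17 leuco triarylmethane tetrapivalate
Product: 18 4-{2-[bis(4-hydroxyphenyl)methyl]-4-(hydroxymethyl)-3-[(4-hydroxyphenyl)ethynyl]phenyl}benzene-1,3-diol (leuco hexaol)
Conditions: NaOMe (8 equiv), MeOH/THF (degassed), rt, Ar; then AcOH
Reagents that add atoms: none
Why: Zemplén-type transesterification removes the three aryl pivalates and the benzylic pivalate in one operation, and in methanol at room temperature the benzylic alkoxide should not add to the neighbouring triple bond, which is deactivated by its phenoxide-bearing aryl group.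

Step 12
Reactants: 18 leuco hexaol
Product: 19 selaginellin F
Conditions: DDQ (1.05 equiv), THF, 0 °C → rt
Reagents that add atoms: none
Why: DDQ dehydrogenation of a leuco triarylmethane: hydride is abstracted from the methine activated by two para-hydroxyphenyl rings and the cation loses a phenolic proton to give the fuchsone-type quinone methide, while the resorcinol ring, the primary benzylic alcohol and the alkyne are much poorer hydride donors.

**Compound list**

1 | (2-bromo-4-chlorophenyl)methanol | OCc1ccc(Cl)cc1Br | starting material
2 | lithium (2-bromo-4-chloro-3-lithiophenyl)methanolate | [Li]OCc1ccc(Cl)c([Li])c1Br | intermediate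
3 | 2-bromo-6-chloro-3-(hydroxymethyl)benzaldehyde | O=Cc1c(Cl)ccc(CO)c1Br | intermediate
4 | (2-bromo-4-chloro-3-formylphenyl)methyl pivalate | O=Cc1c(Cl)ccc(COC(=O)C(C)(C)C)c1Br | intermediate
5 | 4-iodophenol | Oc1ccc(I)cc1 | starting material
6 | 4-iodophenyl pivalate | CC(C)(C)C(=O)Oc1ccc(I)cc1 | intermediate
7 | ethynyltrimethylsilane | C#C[Si](C)(C)C | starting material
8 | 4-[(trimethylsilyl)ethynyl]phenyl pivalate | CC(C)(C)C(=O)Oc1ccc(C#C[Si](C)(C)C)cc1 | intermediate
9 | 4-ethynylphenyl pivalate | CC(C)(C)C(=O)Oc1ccc(C#C)cc1 | intermediate
10 | 4-bromobenzene-1,3-diol (4-bromoresorcinol) | Oc1ccc(Br)c(O)c1 | starting material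
11 | 4-bromo-1,3-phenylene bis(pivalate) | CC(C)(C)C(=O)Oc1ccc(Br)c(OC(=O)C(C)(C)C)c1 | intermediate
12 | 4-(4,4,5,5-tetramethyl-1,3,2-dioxaborolan-2-yl)-1,3-phenylene bis(pivalate) | CC(C)(C)C(=O)Oc1ccc(B2OC(C)(C)C(C)(C)O2)c(OC(=O)C(C)(C)C)c1 | intermediate
13 | (4-chloro-3-formyl-2-{[4-(pivaloyloxy)phenyl]ethynyl}phenyl)methyl pivalate | O=Cc1c(Cl)ccc(COC(=O)C(C)(C)C)c1C#Cc1ccc(OC(=O)C(C)(C)C)cc1 | intermediate
14 | 6-[2,4-bis(pivaloyloxy)phenyl]-3-[(pivaloyloxy)methyl]-2-{[4-(pivaloyloxy)phenyl]ethynyl}benzaldehyde | O=Cc1c(-c2ccc(OC(=O)C(C)(C)C)cc2OC(=O)C(C)(C)C)ccc(COC(=O)C(C)(C)C)c1C#Cc1ccc(OC(=O)C(C)(C)C)cc1 | intermediate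
15 | phenol | Oc1ccccc1 | starting material
16 | racemic benzhydrol: 14 in which CHO has become CH(OH)(4-hydroxyphenyl) | OC(c1ccc(O)cc1)c1c(-c2ccc(OC(=O)C(C)(C)C)cc2OC(=O)C(C)(C)C)ccc(COC(=O)C(C)(C)C)c1C#Cc1ccc(OC(=O)C(C)(C)C)cc1 | intermediate
17 | leuco triarylmethane tetrapivalate: 14 in which CHO has become CH(4-hydroxyphenyl)2 | Oc1ccc(cc1)C(c1ccc(O)cc1)c1c(-c2ccc(OC(=O)C(C)(C)C)cc2OC(=O)C(C)(C)C)ccc(COC(=O)C(C)(C)C)c1C#Cc1ccc(OC(=O)C(C)(C)C)cc1 | intermediate
18 | 4-{2-[bis(4-hydroxyphenyl)methyl]-4-(hydroxymethyl)-3-[(4-hydroxyphenyl)ethynyl]phenyl}benzene-1,3-diol | Oc1ccc(cc1)C(c1ccc(O)cc1)c1c(-c2ccc(O)cc2O)ccc(CO)c1C#Cc1ccc(O)cc1 | intermediate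
19 | selaginellin F | O=C1C=CC(=C(c2ccc(O)cc2)c2c(-c3ccc(O)cc3O)ccc(CO)c2C#Cc2ccc(O)cc2)C=C1 | target

**Step count**

Total: 12 steps. Longest linear sequence: 8 steps (steps 3, 4, 5, 8, 9, 10, 11, 12, from 4-iodophenol); the ring A line from 1 has 7 steps.

**Steps most likely to fail**

Step 10. Attack of phenol on the shielded carbonyl may be slow enough that protonation of the triple bond takes over, leading to closure onto the carbonyl oxygen or hydroarylation, and some ortho attack of phenol may occur. The fallback forms the two bonds one at a time and needs only weak acid. It sets out from 14. 4-(tert-Butyldimethylsilyloxy)phenylmagnesium bromide F1, made from commercial (4-bromophenoxy)(tert-butyl)dimethylsilane and Mg in THF, would be added at −78 °C, where the aldehyde is far more electrophilic than the hindered pivalates, to give the racemic silyl-protected benzhydrol F2. This carbinol should ionise with catalytic CF3CO2H in CH2Cl2 at 0 °C, and the cation would take up phenol 15 at its para carbon to give the racemic mono-silylated leuco triarylmethane F3. NaOMe in MeOH/THF would then remove the four pivalates and the aryl silyl ether together, and the sequence comes back to the route at 18.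

Step 9. Under basic conditions the ortho-acyloxy boronate may lose boron by protodeboronation, or the pivalates may be cleaved, before transmetalation occurs. The fallback is a base-free transmetalation from tin and sets out from 11. Stannylation with hexabutylditin (Pd(PPh3)4, toluene, 110 °C) would give 4-(tributylstannyl)-1,3-phenylene bis(pivalate) F4. A Stille coupling of F4 with chloride 13 (Pd2(dba)3, P(t-Bu)3, CsF, 1,4-dioxane, 90 °C) then comes back to the route at 14.

Step 12. With six free hydroxyl groups the oxidant may also attack the resorcinol ring or the 4-hydroxyphenyl alkyne, or the new quinone methide may be over-oxidised. The fallback oxidises before deprotection, when only the bis(4-hydroxyphenyl)methine is electron-rich, and sets out from 17. DDQ in THF would give the quinone methide tetrapivalate F5. NaOMe in degassed MeOH/THF then cleaves the esters, the fuchsone being held as its delocalised phenolate until AcOH is added, and the sequence comes back to the route at 19.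

**Further compounds**

F1 | step 10 | 4-(tert-butyldimethylsilyloxy)phenylmagnesium bromide | CC(C)(C)[Si](C)(C)Oc1ccc([Mg]Br)cc1
F2 | step 10 | racemic silyl-protected benzhydrol: 14 in which CHO has become CH(OH)[4-(tert-butyldimethylsilyloxy)phenyl] | OC(c1ccc(O[Si](C)(C)C(C)(C)C)cc1)c1c(-c2ccc(OC(=O)C(C)(C)C)cc2OC(=O)C(C)(C)C)ccc(COC(=O)C(C)(C)C)c1C#Cc1ccc(OC(=O)C(C)(C)C)cc1
F3 | step 10 | racemic mono-silylated leuco triarylmethane: 17 in which one phenolic OH is a tert-butyldimethylsilyl ether | Oc1ccc(cc1)C(c1ccc(O[Si](C)(C)C(C)(C)C)cc1)c1c(-c2ccc(OC(=O)C(C)(C)C)cc2OC(=O)C(C)(C)C)ccc(COC(=O)C(C)(C)C)c1C#Cc1ccc(OC(=O)C(C)(C)C)cc1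
F4 | step 9 | 4-(tributylstannyl)-1,3-phenylene bis(pivalate) | CCCC[Sn](CCCC)(CCCC)c1ccc(OC(=O)C(C)(C)C)cc1OC(=O)C(C)(C)C
F5 | step 12 | quinone methide tetrapivalate: selaginellin F with ring D, ring C and CH2OH oxygens as pivalates | O=C1C=CC(=C(c2ccc(O)cc2)c2c(-c3ccc(OC(=O)C(C)(C)C)cc3OC(=O)C(C)(C)C)ccc(COC(=O)C(C)(C)C)c2C#Cc2ccc(OC(=O)C(C)(C)C)cc2)C=C1
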